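Retrosynthesis: the O5 and O7 allyl caps are removed last; the pyran is cut at the O(C4')–C2'' bond back to a 3',4'-dihydroxy-5'-prenyl ring B; ring C is cut at O1–C2 and C2–C3 to an acetophenone and a benzoate; the two aryl–prenyl bonds (C8–CH2 and C5'–CH2) are cut last.
Enabling feature: the pyran oxygen is the C4' oxygen of a catechol-type ring B whose other oxygen (3'-OH) stays free and whose C5' carries the pyran carbons, which is the pattern an oxidised 5'-prenylcatechol closes to on its own; ring A is tied to the C4 carbonyl and its oxygens can be capped.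
Forward, ring A piece: C-prenylation of phloroacetophenone, then bis-allylation. Ring B piece: O-propargylation, semihydrogenation and Claisen shift on methyl protocatechuate, then MOM protection.
Assembly: a Claisen condensation joins the pieces; acid closes ring C and frees the catechol; DDQ closes the dimethylpyran ring last; deallylation ends the route.
Stereochemistry: the target has no stereocentre; its only geometric element, the cis C3''=C4'' alkene, is fixed by the six-membered ring.

Key step: step 9

Remark: flavone numbering is used (ring A C5–C8, ring C O1–C4, ring B primed; pyran atoms C2'' = gem-dimethyl carbon, C3'', C4'', with the pyran oxygen on C4'); "prenyl" means 3-methylbut-2-en-1-yl.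

Step 1
Reactants: 1 2,4,6-trihydroxyacetophenone; 2 prenyl bromide (1-bromo-3-methylbut-2-ene)
Product: 3 1-[2,4,6-trihydroxy-3-(3-methylbut-2-en-1-yl)phenyl]ethan-1-one
Conditions: 1 (2 equiv), DBU (1.1 equiv), THF, 0 °C → rt
Reagents that add atoms: none
Why: Base-mediated nuclear C-alkylation of an acylphloroglucinol (Friedel–Crafts-type C-prenylation): the phenoxide reacts at ring carbon with the soft allylic bromide, the two open ring positions are equivalent so only one mono-C-prenyl isomer can form, and the excess of 1 should hold back double prenylation while O-prenyl ethers are removed by chromatography.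

Step 2
Reactants: 3 1-[2,4,6-trihydroxy-3-(3-methylbut-2-en-1-yl)phenyl]ethan-1-one
Product: 4 1-[4,6-bis(allyloxy)-2-hydroxy-3-(3-methylbut-2-en-1-yl)phenyl]ethan-1-one
Conditions: allyl bromide (2.2 equiv), K2CO3 (2.5 equiv), acetone, 50 °C
Reagents that add atoms: allyl bromide, C=CCBr
Why: Williamson ether synthesis: the unchelated 4-OH is alkylated first and, of the two carbonyl-chelated hydroxyls, the one at C6 with an open neighbouring position should react before the one wedged between acetyl and prenyl, which leaves free exactly the phenol that becomes O1 next to the future C8; allyl ethers are chosen because they outlast strong base and the acid of step 8 and leave later under neutral palladium catalysis.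

Step 3
Reactants: 5 methyl 3,4-dihydroxybenzoate; 6 3-chloro-3-methylbut-1-yne
Product: 7 methyl 3-hydroxy-4-[(2-methylbut-3-yn-2-yl)oxy]benzoate
Conditions: 6 (1.3 equiv), K2CO3 (1.1 equiv), KI (cat.), CuI (cat.), acetone, 50 °C, N2
Reagents that add atoms: none
Why: Copper-catalysed O-alkylation of a phenol with a tertiary propargylic chloride (through the easily ionised copper acetylide): with one equivalent of carbonate the phenoxide formed is that of the 4-OH, the more acidic hydroxyl because it is para to the ester, so the ether should form there and any 3-O isomer or bis-ether is separated.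

Step 4
Reactants: 7 methyl 3-hydroxy-4-[(2-methylbut-3-yn-2-yl)oxy]benzoate
Product: 8 methyl 3-hydroxy-4-[(2-methylbut-3-en-2-yl)oxy]benzoate
Conditions: H2 (1 atm), Pd/CaCO3 poisoned with Pb(OAc)2 (Lindlar catalyst), quinoline, EtOAc, rt
Reagents that add atoms: none
Why: Lindlar semihydrogenation: the poisoned palladium surface reduces the terminal alkyne to the alkene and stops, leaving arene, ester and the tertiary allylic ether untouched.

Step 5
Reactants: 8 methyl 3-hydroxy-4-[(2-methylbut-3-en-2-yl)oxy]benzoate
Product: 10 methyl 3,4-dihydroxy-5-(3-methylbut-2-en-1-yl)benzoate, via cyclohexadienone 9 (not isolated)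
Conditions: N,N-diethylaniline, 130 °C
Reagents that add atoms: none
Why: Aromatic Claisen rearrangement: the [3,3] shift delivers the allyl unit with inversion, so the 1,1-dimethylallyl ether becomes a linear prenyl group on C5, the only ortho position of O4 that carries hydrogen (C3 holds the hydroxyl), and enolisation of dienone 9 restores the arene, the basic amine solvent suppressing acid-catalysed chroman formation from the product.

Step 6
Reactants: 10 methyl 3,4-dihydroxy-5-(3-methylbut-2-en-1-yl)benzoate
Product: 11 methyl 3,4-bis(methoxymethoxy)-5-(3-methylbut-2-en-1-yl)benzoate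
Conditions: MOMCl (3 equiv), iPr2NEt (4 equiv), CH2Cl2, 0 °C → rt
Reagents that add atoms: chloromethyl methyl ether (MOMCl), COCCl
Why: Methoxymethyl ether (acetal) protection of both phenols: the MOM groups remove the acidic protons that would quench the enolate of step 7, tolerate strong base and are cleaved by the same acid that closes ring C.

Step 7
Reactants: 4 1-[4,6-bis(allyloxy)-2-hydroxy-3-(3-methylbut-2-en-1-yl)phenyl]ethan-1-one; 11 methyl 3,4-bis(methoxymethoxy)-5-(3-methylbut-2-en-1-yl)benzoate
Product: 12 1-[4,6-bis(allyloxy)-2-hydroxy-3-(3-methylbut-2-en-1-yl)phenyl]-3-[3,4-bis(methoxymethoxy)-5-(3-methylbut-2-en-1-yl)phenyl]propane-1,3-dione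
Conditions: 4, LiHMDS (4 equiv), THF, −78 °C; then 11, −78 °C → rt; aq. NH4Cl
Reagents that add atoms: none
Why: Crossed Claisen condensation: the ester has no alpha hydrogen, the phenoxide–enolate dianion of 4 attacks it at carbon, and deprotonation of the resulting 1,3-diketone by the excess amide base pulls the equilibrium to product.

Step 8
Reactants: 12 1-[4,6-bis(allyloxy)-2-hydroxy-3-(3-methylbut-2-en-1-yl)phenyl]-3-[3,4-bis(methoxymethoxy)-5-(3-methylbut-2-en-1-yl)phenyl]propane-1,3-dione
Product: 14 5,7-bis(allyloxy)-2-[3,4-dihydroxy-5-(3-methylbut-2-en-1-yl)phenyl]-8-(3-methylbut-2-en-1-yl)-4H-chromen-4-one, via bis(methoxymethyl) flavone 13 (not isolated)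
Conditions: HCl (2 M in MeOH), 50 °C
Reagents that add atoms: none
Why: Acid-catalysed cyclodehydration of an ortho-hydroxyaryl 1,3-diketone (the ring-closing stage of a Baker–Venkataraman flavone synthesis) followed by acetal methanolysis: the single free ring A phenol adds to the ring B-side carbonyl and water is lost to give the 4-pyranone, which fixes the prenyl group at C8, and methanolic HCl then strips the two MOM groups while the allyl ethers and the prenyl double bonds should survive the short, mild treatment.

Step 9
Reactants: 14 5,7-bis(allyloxy)-2-[3,4-dihydroxy-5-(3-methylbut-2-en-1-yl)phenyl]-8-(3-methylbut-2-en-1-yl)-4H-chromen-4-one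
Product: 17 5,7-bis(allyloxy)-2-(8-hydroxy-2,2-dimethyl-2H-chromen-6-yl)-8-(3-methylbut-2-en-1-yl)-4H-chromen-4-one, via ortho-quinone 15 (not isolated), via ortho-quinone methide 16 (not isolated)
Conditions: DDQ (1.05 equiv), dioxane, rt → 60 °C
Reagents that add atoms: none
Why: DDQ removes two electrons and two protons from the 3',4'-catechol to give ortho-quinone 15, whose prenyl CH2 on C5' then loses a proton while O3' is reprotonated (a vinylogous enolisation through ring B), giving the (Z)-ortho-quinone methide 16 with the chain O=C4'–C5'=C4''H–C3''H=C2''Me2. This 1-oxatriene closes thermally by a disrotatory oxa-6π electrocyclisation that forms the O(C4')–C2'' bond, the cis C3''=C4'' alkene and the rearomatised ring B in one event; the pyran is the only ring made and its closure is pericyclic, not a polar addition. The closest known chemistry is the DDQ cyclodehydrogenation of ortho-prenylphenols to 2,2-dimethyl-2H-chromenes and the isomerisation of prenylquinones to chromenols. No stereocentre is created. The step needs oxidation of ring B alone and closure on O4' alone: the free catechol is by far the most easily oxidised site, because ring A carries only allyl ethers, is conjugated to the C4 carbonyl and offers the 8-prenyl group no free ortho oxygen (O7 is capped, O1 belongs to ring C), and on ring B only O4' is ortho to the prenyl group, so the 3'-OH must return as a free phenol. One equivalent of oxidant should keep the product, now a monophenol, from being oxidised further.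

Step 10
Reactants: 17 5,7-bis(allyloxy)-2-(8-hydroxy-2,2-dimethyl-2H-chromen-6-yl)-8-(3-methylbut-2-en-1-yl)-4H-chromen-4-one
Product: 18 5,7-dihydroxy-2-(8-hydroxy-2,2-dimethyl-2H-chromen-6-yl)-8-(3-methylbut-2-en-1-yl)-4H-chromen-4-one (CNP0256598.0)
Conditions: Pd(PPh3)4 (5 mol %), morpholine (10 equiv), THF, rt
Reagents that add atoms: none
Why: Palladium-catalysed deallylation (Tsuji–Trost type): zerovalent palladium ionises the two aryl allyl ethers to a pi-allyl complex that morpholine traps, whereas the C-bound prenyl groups have no leaving group and the pyran C2''–O bond, a tertiary allylic ether locked in a cis ring alkene, should ionise far more slowly.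

Compound list
1 | 2,4,6-trihydroxyacetophenone | CC(=O)c1c(O)cc(O)cc1O | starting material
2 | prenyl bromide (1-bromo-3-methylbut-2-ene) | CC(C)=CCBr | starting material
3 | 1-[2,4,6-trihydroxy-3-(3-methylbut-2-en-1-yl)phenyl]ethan-1-one | CC(=O)c1c(O)cc(O)c(CC=C(C)C)c1O | intermediate
4 | 1-[4,6-bis(allyloxy)-2-hydroxy-3-(3-methylbut-2-en-1-yl)phenyl]ethan-1-one | CC(=O)c1c(OCC=C)cc(OCC=C)c(CC=C(C)C)c1O | intermediate
5 | methyl 3,4-dihydroxybenzoate | COC(=O)c1ccc(O)c(O)c1 | starting material
6 | 3-chloro-3-methylbut-1-yne | CC(C)(Cl)C#C | starting material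
7 | methyl 3-hydroxy-4-[(2-methylbut-3-yn-2-yl)oxy]benzoate | COC(=O)c1ccc(OC(C)(C)C#C)c(O)c1 | intermediate
8 | methyl 3-hydroxy-4-[(2-methylbut-3-en-2-yl)oxy]benzoate | COC(=O)c1ccc(OC(C)(C)C=C)c(O)c1 | intermediate
9 | methyl 5-hydroxy-3-(3-methylbut-2-en-1-yl)-4-oxocyclohexa-1,5-diene-1-carboxylate (racemic, formed in situ) | COC(=O)C1=CC(CC=C(C)C)C(=O)C(O)=C1 | intermediate
10 | methyl 3,4-dihydroxy-5-(3-methylbut-2-en-1-yl)benzoate | COC(=O)c1cc(O)c(O)c(CC=C(C)C)c1 | intermediate
11 | methyl 3,4-bis(methoxymethoxy)-5-(3-methylbut-2-en-1-yl)benzoate | COCOc1cc(C(=O)OC)cc(CC=C(C)C)c1OCOC | intermediate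
12 | 1-[4,6-bis(allyloxy)-2-hydroxy-3-(3-methylbut-2-en-1-yl)phenyl]-3-[3,4-bis(methoxymethoxy)-5-(3-methylbut-2-en-1-yl)phenyl]propane-1,3-dione | C=CCOc1cc(OCC=C)c(C(=O)CC(=O)c2cc(OCOC)c(OCOC)c(CC=C(C)C)c2)c(O)c1CC=C(C)C | intermediate
13 | 5,7-bis(allyloxy)-2-[3,4-bis(methoxymethoxy)-5-(3-methylbut-2-en-1-yl)phenyl]-8-(3-methylbut-2-en-1-yl)-4H-chromen-4-one (formed in situ) | C=CCOc1cc(OCC=C)c2c(=O)cc(-c3cc(OCOC)c(OCOC)c(CC=C(C)C)c3)oc2c1CC=C(C)C | intermediate
14 | 5,7-bis(allyloxy)-2-[3,4-dihydroxy-5-(3-methylbut-2-en-1-yl)phenyl]-8-(3-methylbut-2-en-1-yl)-4H-chromen-4-one | C=CCOc1cc(OCC=C)c2c(=O)cc(-c3cc(O)c(O)c(CC=C(C)C)c3)oc2c1CC=C(C)C | intermediate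
15 | 5-[5,7-bis(allyloxy)-8-(3-methylbut-2-en-1-yl)-4-oxo-4H-chromen-2-yl]-3-(3-methylbut-2-en-1-yl)cyclohexa-3,5-diene-1,2-dione (ortho-quinone, formed in situ) | C=CCOc1cc(OCC=C)c2c(=O)cc(C3=CC(=O)C(=O)C(CC=C(C)C)=C3)oc2c1CC=C(C)C | intermediate
16 | 4-[5,7-bis(allyloxy)-8-(3-methylbut-2-en-1-yl)-4-oxo-4H-chromen-2-yl]-2-hydroxy-6-[(Z)-3-methylbut-2-en-1-ylidene]cyclohexa-2,4-dien-1-one (ortho-quinone methide, formed in situ) | C=CCOc1cc(OCC=C)c2c(=O)cc(C3=C/C(=C/C=C(C)C)C(=O)C(O)=C3)oc2c1CC=C(C)C | intermediate
17 | 5,7-bis(allyloxy)-2-(8-hydroxy-2,2-dimethyl-2H-chromen-6-yl)-8-(3-methylbut-2-en-1-yl)-4H-chromen-4-one | C=CCOc1cc(OCC=C)c2c(=O)cc(-c3cc(O)c4c(c3)C=CC(C)(C)O4)oc2c1CC=C(C)C | intermediate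
18 | 5,7-dihydroxy-2-(8-hydroxy-2,2-dimethyl-2H-chromen-6-yl)-8-(3-methylbut-2-en-1-yl)-4H-chromen-4-one | CC(C)=CCc1c(O)cc(O)c2c(=O)cc(-c3cc(O)c4c(c3)C=CC(C)(C)O4)oc12 | target

Total step count: 10. Longest linear sequence: 8 steps (5 to 18 through steps 3 to 10); the ring A branch (steps 1 and 2) joins at step 7.

Steps most likely to fail

Step 9. The ortho-quinone may be consumed by dimerisation, conjugate addition or further oxidation before the prototropic shift to the quinone methide takes place, and the phenolic product may be over-oxidised. The fallback closes the pyran before the flavone is built; it sets out from 7 and returns to the route at 17. Heating 7 in N,N-diethylaniline at about 190 °C (propargyl Claisen shift, 1,5-hydrogen shift to the same kind of ortho-quinone methide, oxa-6π closure) should give methyl 8-hydroxy-2,2-dimethyl-2H-chromene-6-carboxylate F1. MOMCl and iPr2NEt in CH2Cl2 then give methyl 8-(methoxymethoxy)-2,2-dimethyl-2H-chromene-6-carboxylate F2. Condensation of F2 with the dianion of 4 under the conditions of step 7 gives 1-[4,6-bis(allyloxy)-2-hydroxy-3-(3-methylbut-2-en-1-yl)phenyl]-3-[8-(methoxymethoxy)-2,2-dimethyl-2H-chromen-6-yl]propane-1,3-dione F3. Methanolic HCl as in step 8, kept as cool as conversion allows, closes ring C and frees the phenol to give 17.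

Step 8. Acid may add a phenol across its neighbouring prenyl double bond (chroman formation on ring A before ring C closes, or on ring B once the C4' hydroxyl is free) in competition with cyclodehydration and acetal cleavage. The fallback separates the two events and avoids a strong protic acid; it sets out from 12 and returns at 14. Ring C is closed in NaOAc-buffered AcOH at 100 °C and 13 is isolated. The MOM acetals of 13 are then cleaved with ZnBr2 and n-PrSH in CH2Cl2 at 0 °C, a Lewis acid and soft nucleophile combination that should not protonate a trisubstituted alkene. No compound outside the list arises (F0).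

Step 7. Acyl transfer from an electron-rich methyl ester to a hindered, doubly deprotonated ketone may be slow, giving incomplete conversion or retro-Claisen cleavage on warming. The fallback makes the same C2–C3 bond intramolecularly; it sets out from 11 and returns at 12. Saponification with LiOH in THF–H2O gives 3,4-bis(methoxymethoxy)-5-(3-methylbut-2-en-1-yl)benzoic acid F4. Esterification of F4 with the phenol of 4 (EDC·HCl, DMAP, CH2Cl2) gives 2-acetyl-3,5-bis(allyloxy)-6-(3-methylbut-2-en-1-yl)phenyl 3,4-bis(methoxymethoxy)-5-(3-methylbut-2-en-1-yl)benzoate F5. KOtBu in THF at 0 °C → rt then effects the Baker–Venkataraman O-to-C acyl shift to 12.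

Further compounds
F1 | step 9 | methyl 8-hydroxy-2,2-dimethyl-2H-chromene-6-carboxylate | COC(=O)c1cc(O)c2c(c1)C=CC(C)(C)O2
F2 | step 9 | methyl 8-(methoxymethoxy)-2,2-dimethyl-2H-chromene-6-carboxylate | COCOc1cc(C(=O)OC)cc2c1OC(C)(C)C=C2
F3 | step 9 | 1-[4,6-bis(allyloxy)-2-hydroxy-3-(3-methylbut-2-en-1-yl)phenyl]-3-[8-(methoxymethoxy)-2,2-dimethyl-2H-chromen-6-yl]propane-1,3-dione | C=CCOc1cc(OCC=C)c(C(=O)CC(=O)c2cc(OCOC)c3c(c2)C=CC(C)(C)O3)c(O)c1CC=C(C)C
F0 | step 8 | none | none
F4 | step 7 | 3,4-bis(methoxymethoxy)-5-(3-methylbut-2-en-1-yl)benzoic acid | COCOc1cc(C(=O)O)cc(CC=C(C)C)c1OCOC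
F5 | step 7 | 2-acetyl-3,5-bis(allyloxy)-6-(3-methylbut-2-en-1-yl)phenyl 3,4-bis(methoxymethoxy)-5-(3-methylbut-2-en-1-yl)benzoate | CC(=O)c1c(OCC=C)cc(OCC=C)c(CC=C(C)C)c1OC(=O)c2cc(OCOC)c(OCOC)c(CC=C(C)C)c2
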